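**Retrosynthetic overview**
- The oxirane is formed last, by invertive closure of a C3 tertiary alkoxide onto a C2 mesylate of a 2,3-diol (aryl ether already in place).
- The C3 carbinol comes from chelate-controlled methyl addition to an α-hydroxy ketone; the C2 stereocentre is bought in methyl (S)-glycidate and controls C3.
- The C3–C4 ketone bond joins the two chiral-pool halves in a nickel-electrocatalytic acyl–alkyl cross-electrophile coupling (thioester + primary iodide).
- The iodide comes from the L-glutamic-acid-derived hydroxymethyl lactone by trans-selective enolate methylation (C5 controls C7).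
- Ring order: coumarin and γ-lactone are bought as rings; the epoxide ring is made in the final step.

Assumption: 7-hydroxy-8-methoxycoumarin, methyl (S)-glycidate and (S)-5-(hydroxymethyl)dihydrofuran-2(3H)-one are taken as catalogue compounds; side-chain carbons are called C1 (ArOCH2) to C8 (lactone C=O).

**Step 1**
Reactants: 1 (S)-5-(hydroxymethyl)dihydrofuran-2(3H)-one
Product: 2 (S)-5-[(trityloxy)methyl]dihydrofuran-2(3H)-one
Conditions: TrCl (1.1 equiv), pyridine, DMAP (cat.), CH2Cl2, 23 °C
Reagents that add atoms: trityl chloride, ClC(c1ccccc1)(c1ccccc1)c1ccccc1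
Why: Tritylation of the primary alcohol (SN1-type etherification) installs the bulky group that shields one lactone face in the next step; C5 is the bought stereocentre and is not touched.

**Step 2**
Reactants: 2 (S)-5-[(trityloxy)methyl]dihydrofuran-2(3H)-one
Product: 3 (3R,5S)-3-methyl-5-[(trityloxy)methyl]dihydrofuran-2(3H)-one
Conditions: LiN(iPr)2 (1.1 equiv), THF, −78 °C; MeI (3 equiv), −78 → −40 °C
Reagents that add atoms: iodomethane, CI
Why: Lithium enolate alkylation; MeI attacks the enolate face anti to the C5 trityloxymethyl group, so the bought C5 centre sets the new α-centre as the trans (3R) isomer.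

**Step 3**
Reactants: 3 (3R,5S)-3-methyl-5-[(trityloxy)methyl]dihydrofuran-2(3H)-one
Product: 4 (3R,5S)-5-(hydroxymethyl)-3-methyldihydrofuran-2(3H)-one
Conditions: 80% aq. AcOH, 50 °C
Reagents that add atoms: none
Why: Acid-catalysed SN1 cleavage of the trityl ether; the lactone and both stereocentres are unaffected under these non-basic conditions.

**Step 4**
Reactants: 4 (3R,5S)-5-(hydroxymethyl)-3-methyldihydrofuran-2(3H)-one
Product: 5 (3R,5S)-5-(iodomethyl)-3-methyldihydrofuran-2(3H)-one
Conditions: PPh3 (1.2 equiv), I2 (1.2 equiv), imidazole (1.5 equiv), CH2Cl2, 0 → 23 °C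
Reagents that add atoms: iodine, II
Why: Appel-type iodination (SN2 of iodide on the alkoxyphosphonium at the primary carbon); no stereocentre is involved.

**Step 5**
Reactants: 6 7-hydroxy-8-methoxy-2H-chromen-2-one, 7 methyl (S)-oxirane-2-carboxylate
Product: 9 (S)-2-hydroxy-3-[(8-methoxy-2-oxo-2H-chromen-7-yl)oxy]propanoic acid, via methyl ester 8 (not isolated)
Conditions: CsF (0.2 equiv), DMF, 60 °C; then LiOH (2.5 equiv), THF/H2O, 0 °C; then 1 M HCl to pH 2
Reagents that add atoms: lithium hydroxide, [Li+].[OH-]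
Why: Phenoxide SN2 opening of the glycidate at the unhindered terminal carbon leaves the bought C2 centre untouched, and saponification then frees the acid; the coumarin lactone re-closes on acidification.

**Step 6**
Reactants: 9 (S)-2-hydroxy-3-[(8-methoxy-2-oxo-2H-chromen-7-yl)oxy]propanoic acid
Product: 10 S-(pyridin-2-yl) (S)-2-hydroxy-3-[(8-methoxy-2-oxo-2H-chromen-7-yl)oxy]propanethioate
Conditions: 2,2′-dipyridyl disulfide (1.2 equiv), PPh3 (1.2 equiv), MeCN, 0 → 23 °C
Reagents that add atoms: 2,2′-dipyridyl disulfide, c1ccc(SSc2ccccn2)nc1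
Why: Mukaiyama redox condensation (acyloxyphosphonium then thiolate) activates the carboxyl group selectively beside the free secondary hydroxyl, as in hydroxy-acid thioester activation, and uses no base that could epimerise C2.

**Step 7**
Reactants: 10 S-(pyridin-2-yl) (S)-2-hydroxy-3-[(8-methoxy-2-oxo-2H-chromen-7-yl)oxy]propanethioate, 5 (3R,5S)-5-(iodomethyl)-3-methyldihydrofuran-2(3H)-one
Product: 11 7-{[(2S)-2-hydroxy-4-[(2S,4R)-4-methyl-5-oxooxolan-2-yl]-3-oxobutyl]oxy}-8-methoxy-2H-chromen-2-one
Conditions: 10 (1.0 equiv), 5 (1.5 equiv), NiBr2(dme) (10 mol %), dtbbpy (12 mol %), NaI (1 equiv), DMA, undivided cell, Zn anode, reticulated vitreous carbon cathode, 5 mA constant current, 2.5 F/mol, 23 °C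
Reagents that add atoms: none
Why: Proposed new method: a nickel-electrocatalytic acyl–alkyl cross-electrophile coupling in which cathodically generated zerovalent nickel (dtbbpy) inserts into the C(acyl)–S bond of the unprotected α-hydroxy thioester, monovalent nickel abstracts iodine from 5 to give the β-acyloxy primary radical (stable as a radical, whereas the corresponding organozinc would ring-open by β-elimination), the acyl-nickel captures it and trivalent nickel reductively eliminates the C3–C4 ketone bond, with Zn2+ from the anode binding the released thiolate and iodide and no stereocentre touched; the closest known reaction types are the nickel-catalysed reductive ketone synthesis from S-2-pyridyl thioesters and alkyl iodides with zinc powder and nickel-electrocatalytic cross-electrophile coupling of alkyl halides.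

**Step 8**
Reactants: 11 7-{[(2S)-2-hydroxy-4-[(2S,4R)-4-methyl-5-oxooxolan-2-yl]-3-oxobutyl]oxy}-8-methoxy-2H-chromen-2-one
Product: 12 7-{[(2S,3R)-2,3-dihydroxy-3-methyl-4-[(2S,4R)-4-methyl-5-oxooxolan-2-yl]butyl]oxy}-8-methoxy-2H-chromen-2-one
Conditions: MeTi(OiPr)3 (3 equiv), CH2Cl2, −40 → 0 °C; aq. NH4F work-up
Reagents that add atoms: methyltitanium triisopropoxide, C[Ti](OC(C)C)(OC(C)C)OC(C)C
Why: Cram-chelate addition to an α-hydroxy ketone: the C2 hydroxyl exchanges onto titanium, and methyl attacks the five-membered titanium chelate (C2–O and C3=O) on the face anti to CH2OAr, so the bought (2S) centre sets C3 as R; the non-basic reagent spares both lactones and avoids β-elimination of the β-acyloxy ketone.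

**Step 9**
Reactants: 12 7-{[(2S,3R)-2,3-dihydroxy-3-methyl-4-[(2S,4R)-4-methyl-5-oxooxolan-2-yl]butyl]oxy}-8-methoxy-2H-chromen-2-one
Product: 14 8-methoxy-7-{[(2R,3R)-3-methyl-3-{[(2S,4R)-4-methyl-5-oxooxolan-2-yl]methyl}oxiran-2-yl]methoxy}-2H-chromen-2-one, via mesylate 13 (not isolated)
Conditions: MsCl (1.2 equiv), Et3N (2 equiv), CH2Cl2, −20 °C; then DBU (3 equiv), 23 → 40 °C
Reagents that add atoms: none
Why: Selective sulfonylation of the secondary hydroxyl, then intramolecular Williamson (SN2) closure by the tertiary alkoxide, inverts C2 (S to R) and retains C3, giving the trans (2R,3R) oxirane stereospecifically.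

**Compound list**
1 | (S)-5-(hydroxymethyl)dihydrofuran-2(3H)-one | OC[C@@H]1CCC(=O)O1 | starting material
2 | (S)-5-[(trityloxy)methyl]dihydrofuran-2(3H)-one | C(OC[C@@H]1CCC(=O)O1)(c2ccccc2)(c3ccccc3)c4ccccc4 | intermediate
3 | (3R,5S)-3-methyl-5-[(trityloxy)methyl]dihydrofuran-2(3H)-one | C(OC[C@@H]1C[C@@H](C)C(=O)O1)(c2ccccc2)(c3ccccc3)c4ccccc4 | intermediate
4 | (3R,5S)-5-(hydroxymethyl)-3-methyldihydrofuran-2(3H)-one | OC[C@@H]1C[C@@H](C)C(=O)O1 | intermediate
5 | (3R,5S)-5-(iodomethyl)-3-methyldihydrofuran-2(3H)-one | IC[C@@H]1C[C@@H](C)C(=O)O1 | intermediate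
6 | 7-hydroxy-8-methoxy-2H-chromen-2-one | COc1c(O)ccc2ccc(=O)oc12 | starting material
7 | methyl (S)-oxirane-2-carboxylate | COC(=O)[C@@H]1CO1 | starting material
8 | methyl (S)-2-hydroxy-3-[(8-methoxy-2-oxo-2H-chromen-7-yl)oxy]propanoate | COc1c(OC[C@H](O)C(=O)OC)ccc2ccc(=O)oc12 | intermediate
9 | (S)-2-hydroxy-3-[(8-methoxy-2-oxo-2H-chromen-7-yl)oxy]propanoic acid | COc1c(OC[C@H](O)C(=O)O)ccc2ccc(=O)oc12 | intermediate
10 | S-(pyridin-2-yl) (S)-2-hydroxy-3-[(8-methoxy-2-oxo-2H-chromen-7-yl)oxy]propanethioate | COc1c(OC[C@H](O)C(=O)Sc3ccccn3)ccc2ccc(=O)oc12 | intermediate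
11 | 7-{[(2S)-2-hydroxy-4-[(2S,4R)-4-methyl-5-oxooxolan-2-yl]-3-oxobutyl]oxy}-8-methoxy-2H-chromen-2-one | COc1c(OC[C@H](O)C(=O)C[C@@H]3C[C@@H](C)C(=O)O3)ccc2ccc(=O)oc12 | intermediate
12 | 7-{[(2S,3R)-2,3-dihydroxy-3-methyl-4-[(2S,4R)-4-methyl-5-oxooxolan-2-yl]butyl]oxy}-8-methoxy-2H-chromen-2-one | COc1c(OC[C@H](O)[C@](C)(O)C[C@@H]3C[C@@H](C)C(=O)O3)ccc2ccc(=O)oc12 | intermediate
13 | (2S,3R)-3-hydroxy-1-[(8-methoxy-2-oxo-2H-chromen-7-yl)oxy]-3-methyl-4-[(2S,4R)-4-methyl-5-oxooxolan-2-yl]butan-2-yl methanesulfonate | COc1c(OC[C@H](OS(C)(=O)=O)[C@](C)(O)C[C@@H]3C[C@@H](C)C(=O)O3)ccc2ccc(=O)oc12 | intermediate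
14 | 8-methoxy-7-{[(2R,3R)-3-methyl-3-{[(2S,4R)-4-methyl-5-oxooxolan-2-yl]methyl}oxiran-2-yl]methoxy}-2H-chromen-2-one | COc1c(OC[C@H]2O[C@]2(C)C[C@@H]2C[C@@H](C)C(=O)O2)ccc2ccc(=O)oc12 | target

**Step count and risks**
Total step count: 9. Longest linear sequence: 7 (steps 1, 2, 3, 4, 7, 8, 9).

Steps most likely to fail:

Step 7 (the proposed new coupling). Risks are β-acyloxy elimination from an alkyl-nickel intermediate, acyl transfer to the free hydroxyl, and base sensitivity of the β-acyloxy ketone product. The fallback sets out from 10 and gives up the electrocatalytic, protecting-group-free design for known stoichiometric-reductant chemistry. The hydroxyl is silylated (TESOTf, 2,6-lutidine, CH2Cl2, −78 °C) to the O-triethylsilyl thioester F1. F1 is coupled with 5 under the established nickel-catalysed thioester–alkyl iodide ketone synthesis (NiCl2(dme), dtbbpy, Zn powder, DMA, 23 °C) to the silyloxy ketone F2. The silyl ether is then cleaved (AcOH/THF/H2O, 23 °C) and the route is rejoined at 11.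

Step 8 (chelate-controlled methyl addition). Risks are an insufficient diastereomer ratio at C3 and slow addition to the ketone. The fallback sets out from 11 and switches to magnesium chelation of an α-alkoxy ketone. The hydroxyl is protected with 4-methoxybenzyl trichloroacetimidate and La(OTf)3 (cat.) to the PMB ether ketone F3. MeMgBr in THF at −78 °C (Cram–Still five-membered magnesium chelate, same facial sense) gives the PMB ether tertiary alcohol F4. DDQ in CH2Cl2/pH 7 buffer removes the PMB group and the route is rejoined at 12.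

Step 5 (glycidate opening and saponification). Risks are attack at C2 or ester exchange, and handling of the base-labile coumarin. The fallback sets out from 6 and builds the acid by oxidation instead. Compound 6 is heated with (R)-glycidol F5 (Et3N cat., EtOH, 70 °C; attack at the terminal carbon) to give the aryloxy diol F6. The primary alcohol is then oxidised selectively (TEMPO, NaOCl cat., NaClO2, pH 6.7 buffer, MeCN) to the acid, and the route is rejoined at 9.

**Further compounds**
F1 | step 7 | S-(pyridin-2-yl) (S)-3-[(8-methoxy-2-oxo-2H-chromen-7-yl)oxy]-2-[(triethylsilyl)oxy]propanethioate | COc1c(OC[C@H](O[Si](CC)(CC)CC)C(=O)Sc3ccccn3)ccc2ccc(=O)oc12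
F2 | step 7 | 8-methoxy-7-{[(2S)-4-[(2S,4R)-4-methyl-5-oxooxolan-2-yl]-3-oxo-2-[(triethylsilyl)oxy]butyl]oxy}-2H-chromen-2-one | COc1c(OC[C@H](O[Si](CC)(CC)CC)C(=O)C[C@@H]3C[C@@H](C)C(=O)O3)ccc2ccc(=O)oc12
F3 | step 8 | 8-methoxy-7-{[(2S)-2-[(4-methoxybenzyl)oxy]-4-[(2S,4R)-4-methyl-5-oxooxolan-2-yl]-3-oxobutyl]oxy}-2H-chromen-2-one | COc1c(OC[C@H](OCc3ccc(OC)cc3)C(=O)C[C@@H]4C[C@@H](C)C(=O)O4)ccc2ccc(=O)oc12
F4 | step 8 | 7-{[(2S,3R)-3-hydroxy-2-[(4-methoxybenzyl)oxy]-3-methyl-4-[(2S,4R)-4-methyl-5-oxooxolan-2-yl]butyl]oxy}-8-methoxy-2H-chromen-2-one | COc1c(OC[C@H](OCc3ccc(OC)cc3)[C@](C)(O)C[C@@H]4C[C@@H](C)C(=O)O4)ccc2ccc(=O)oc12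
F5 | step 5 | (R)-oxiran-2-ylmethanol | OC[C@@H]1CO1
F6 | step 5 | 7-{[(2R)-2,3-dihydroxypropyl]oxy}-8-methoxy-2H-chromen-2-one | COc1c(OC[C@H](O)CO)ccc2ccc(=O)oc12
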